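**Plan**
1. Retrosynthesis: the two acyl–O bonds of the identical 4-hydroxybenzoates are cut first, giving a C3-CH2OH / C5-allylic diol. Both CH2OH carbons are raised to the ester level and C3 is epimerised (trans back to cis). The C2–C3 bond of the dihydrofuran (ring B) is then cut to a diazo carbon at C3 and an O1–CH2–aryl ether at C2. Last come the C3a–C3 bond, the side-chain C=C and the O1–CH2 bond.
2. Forward: the syringyl alcohol (ring C) and 5-iodovanillin (ring A) are joined through O1. The C5 chain is built, the diazoacetate is attached at C3a, and ring B, the only ring to be made, is closed by rhodium-carbenoid C–H insertion. Epimerisation, double ester reduction, double acylation and global desilylation finish the route.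
3. Enabling feature: the C2–H bond is both benzylic to ring C and alpha to O1, and it lies 1,5 to C3 along C3–C3a–C7a–O1–C2. C3 bears an aryl donor (ring A) and a CH2O carbon that can be carried as an ester acceptor, so C3 can be a donor/acceptor carbene and C2 a plain achiral benzyl ether CH2.
4. Helpers: the diazo group leaves as N2 in the key step, and the ester oxidation level is removed by reduction in step 8.
5. Stereochemistry: C2 (S) comes from the chiral dirhodium catalyst, which chooses between two enantiotopic benzylic hydrogens. C3 is first set cis (kinetic) and then relayed from C2 by thermodynamic epimerisation to trans. The E-alkene comes from a stabilised ylide.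

Key step: step 6

Assumption: the sense of induction is taken from simple 2-(benzyloxy)phenyl diazoacetates, where the (S)-tert-leucinate catalyst leads to the (2R,3S)-cis series, so the (R)-catalyst is specified for 2S; if the sense inverts on this substrate, the antipodal catalyst takes its place and nothing else changes.

**Step 1**
Reactants: 1 syringaldehyde (4-hydroxy-3,5-dimethoxybenzaldehyde)
Product: 2 3,5-dimethoxy-4-(triisopropylsilyloxy)benzaldehyde
Conditions: TIPSCl (1.3 equiv), imidazole (2.5 equiv), DMAP (cat.), DMF, rt to 40 °C
Reagents that add atoms: triisopropylsilyl chloride, CC(C)[Si](Cl)(C(C)C)C(C)C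
Why: Standard silyl ether formation on an acidic phenol; TIPS, further shielded by the two flanking methoxy groups, is chosen because it must outlast hydride, amine bases and catalytic ethoxide and still leave with fluoride at the end.

**Step 2**
Reactants: 2 3,5-dimethoxy-4-(triisopropylsilyloxy)benzaldehyde
Product: 3 [3,5-dimethoxy-4-(triisopropylsilyloxy)phenyl]methanol
Conditions: NaBH4 (1 equiv), MeOH–THF, 0 °C
Reagents that add atoms: none
Why: Borohydride reduction of an aromatic aldehyde is chemoselective and leaves the aryl silyl ether untouched.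

**Step 3**
Reactants: 3 [3,5-dimethoxy-4-(triisopropylsilyloxy)phenyl]methanol; 4 5-iodovanillin (4-hydroxy-3-iodo-5-methoxybenzaldehyde)
Product: 5 3-iodo-5-methoxy-4-{[3,5-dimethoxy-4-(triisopropylsilyloxy)benzyl]oxy}benzaldehyde
Conditions: PPh3 (1.3 equiv), DIAD (1.3 equiv), THF, 0 °C to rt
Reagents that add atoms: none
Why: Mitsunobu etherification, in which the acidic phenol of 4 (para-formyl, ortho-iodo) is a good pronucleophile for the activated primary benzylic alcohol, and the neutral conditions avoid both a labile electron-rich benzyl halide and carbonate bases that could strip the silyl group.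

**Step 4**
Reactants: 5 the aldehyde of step 3; 6 ethyl (triphenylphosphoranylidene)acetate
Product: 7 ethyl (E)-3-(3-iodo-5-methoxy-4-{[3,5-dimethoxy-4-(triisopropylsilyloxy)benzyl]oxy}phenyl)acrylate
Conditions: toluene, 80 °C
Reagents that add atoms: none
Why: Wittig olefination with a stabilised ylide should give the E-cinnamate selectively and touches neither the aryl iodide, the benzyl ether nor the silyl ether.

**Step 5**
Reactants: 7 the iodo-cinnamate of step 4; 8 ethyl diazoacetate
Product: 9 ethyl (E)-3-[3-(1-diazo-2-ethoxy-2-oxoethyl)-5-methoxy-4-{[3,5-dimethoxy-4-(triisopropylsilyloxy)benzyl]oxy}phenyl]acrylate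
Conditions: Pd(PPh3)4 (5 mol %), Ag2CO3 (0.5 equiv), Et3N (1.3 equiv), 8 (1.8 equiv), toluene, rt
Reagents that add atoms: none
Why: Palladium-catalysed cross-coupling of an aryl iodide with a diazoacetate with retention of the diazo group (oxidative addition of zerovalent palladium into the carbon–iodine bond, silver/amine-assisted palladation of the acidic diazo C–H, reductive elimination), run at room temperature, where the diazo group survives and the trans-disubstituted cinnamate is too poor a Heck partner or dipolarophile to interfere.

**Step 6**
Reactants: 9 the aryl diazoacetate of step 5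
Product: 11 ethyl (2S,3R)-cis-2-[3,5-dimethoxy-4-(triisopropylsilyloxy)phenyl]-5-[(E)-3-ethoxy-3-oxoprop-1-enyl]-7-methoxy-2,3-dihydrobenzofuran-3-carboxylate, via rhodium carbenoid 10 (not isolated)
Conditions: Rh2(R-PTTL)4 (dirhodium tetrakis[N-phthaloyl-(R)-tert-leucinate], 1 mol %), toluene, 4 Å MS, −60 to −40 °C, slow addition of 9
Reagents that add atoms: none
Why: The catalyst expels N2 from 9 to give the donor/acceptor carbenoid 10, whose carbene carbon (future C3) inserts into a benzylic O–CH2 hydrogen (future C2) through a concerted, asynchronous three-centre transition state with hydride-transfer character; the closest known reaction type is the enantioselective intramolecular C–H insertion of 2-(benzyloxy)aryl diazoacetates with phthaloyl-amino-acid dirhodium carboxylates. Ring B is closed as a five-membered ring by 1,5-insertion along C3–C3a–C7a–O1–C2, no other C–H bond can reach the carbene through an unstrained transition state, and the C7 methoxy group buttresses the O1–CH2 bond towards the carbene. C2 is set by the catalyst, whose phthalimide wall should admit only the pro-S of the two enantiotopic benzylic hydrogens, and insertion proceeds with retention to give 2S. C3 is set in the same event: ring C turns away from the catalyst face and ends up cis to the ester (3R, kinetic), which step 7 corrects. The step needs insertion to win over cyclopropanation, addition to ring C, ylide formation and carbene dimerisation. This is secured by the doubly activated C–H held five atoms from the carbene, by the low reactivity of donor/acceptor carbenoids towards an electron-poor trans-disubstituted alkene, by the four-membered ring that an O1 ylide would require, and by slow addition at low temperature.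

**Step 7**
Reactants: 11 the (2S,3R)-cis diester
Product: 12 ethyl (2S,3S)-trans-2-[3,5-dimethoxy-4-(triisopropylsilyloxy)phenyl]-5-[(E)-3-ethoxy-3-oxoprop-1-enyl]-7-methoxy-2,3-dihydrobenzofuran-3-carboxylate
Conditions: NaOEt (0.2 equiv), EtOH–THF, 0 °C to rt; AcOH quench
Reagents that add atoms: none
Why: Base-catalysed epimerisation through the planar C3 ester enolate (alpha to the ester and benzylic) places the ester trans to the C2 aryl group under equilibrium control (3R to 3S), while C2 has no acidic hydrogen and keeps its configuration, the matching ethoxide makes transesterification degenerate, and the catalytic amount and low temperature are meant to spare the TIPS ether and keep beta-elimination of O1 from competing.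

**Step 8**
Reactants: 12 the (2S,3S)-trans diester
Product: 13 (E)-3-{(2S,3R)-2-[3,5-dimethoxy-4-(triisopropylsilyloxy)phenyl]-3-(hydroxymethyl)-7-methoxy-2,3-dihydrobenzofuran-5-yl}prop-2-en-1-ol
Conditions: DIBAL-H (6 equiv), CH2Cl2, −78 to −20 °C; aq. Rochelle salt
Reagents that add atoms: none
Why: Exhaustive DIBAL-H reduction takes the saturated ester and (by 1,2-attack) the cinnamate to the primary and the allylic alcohol in one operation without touching either stereocentre, the E-alkene or the silyl ether (3S becomes 3R only through the change in CIP ranking).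

**Step 9**
Reactants: 14 4-hydroxybenzoic acid
Product: 16 4-(tert-butyldimethylsilyloxy)benzoic acid, via bis-silylated benzoate 15 (not isolated)
Conditions: TBSCl (2.5 equiv), imidazole (5 equiv), DMF, rt; then AcOH–THF–H2O (3:1:1), rt
Reagents that add atoms: tert-butyldimethylsilyl chloride, CC(C)(C)[Si](C)(C)Cl
Why: Exhaustive silylation followed by selective hydrolysis, since the silyl ester of 15 is far more labile to aqueous acetic acid than the aryl silyl ether and only the carboxyl group is set free.

**Step 10**
Reactants: 13 the diol; 16 4-(tert-butyldimethylsilyloxy)benzoic acid (2.6 equiv)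
Product: 17 tris-silyl ether of the target (both hydroxyl groups of 13 esterified with 16; TIPS on the ring C phenol, TBS on both benzoate phenols)
Conditions: EDC (free base, 2.8 equiv), DMAP (0.3 equiv), CH2Cl2, 0 °C to rt
Reagents that add atoms: none
Why: Steglich-type carbodiimide/DMAP esterification acylates both primary hydroxyl groups with the same acid in one operation under near-neutral conditions that affect neither stereocentre nor the allylic system.

**Step 11**
Reactants: 17 the tris-silyl ether
Product: 18 quiquesetinerviusin B
Conditions: TBAF (3.5 equiv), AcOH (4 equiv), THF, 0 °C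
Reagents that add atoms: none
Why: Fluoride-induced cleavage of all three aryl silyl ethers is driven by the strong Si–F bond and the good phenoxide leaving groups, and the acetic acid buffer releases the phenols protonated, so that neither ester nor the C2–O1 bond is attacked.

**Compound list**
1 | syringaldehyde | COc1cc(C=O)cc(OC)c1O | starting material
2 | 3,5-dimethoxy-4-(triisopropylsilyloxy)benzaldehyde | COc1cc(C=O)cc(OC)c1O[Si](C(C)C)(C(C)C)C(C)C | intermediate
3 | [3,5-dimethoxy-4-(triisopropylsilyloxy)phenyl]methanol | COc1cc(CO)cc(OC)c1O[Si](C(C)C)(C(C)C)C(C)C | intermediate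
4 | 5-iodovanillin | COc1cc(C=O)cc(I)c1O | starting material
5 | 3-iodo-5-methoxy-4-{[3,5-dimethoxy-4-(triisopropylsilyloxy)benzyl]oxy}benzaldehyde | COc1cc(C=O)cc(I)c1OCc1cc(OC)c(O[Si](C(C)C)(C(C)C)C(C)C)c(OC)c1 | intermediate
6 | ethyl (triphenylphosphoranylidene)acetate | CCOC(=O)C=P(c1ccccc1)(c1ccccc1)c1ccccc1 | starting material
7 | ethyl (E)-iodo-cinnamate of step 4 | CCOC(=O)/C=C/c1cc(I)c(OCc2cc(OC)c(O[Si](C(C)C)(C(C)C)C(C)C)c(OC)c2)c(OC)c1 | intermediate
8 | ethyl diazoacetate | CCOC(=O)C=[N+]=[N-] | starting material
9 | aryl diazoacetate of step 5 | CCOC(=O)/C=C/c1cc(OC)c(OCc2cc(OC)c(O[Si](C(C)C)(C(C)C)C(C)C)c(OC)c2)c(c1)C(=[N+]=[N-])C(=O)OCC | intermediate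
10 | rhodium carbenoid of 9 (Rh stands for the Rh2(R-PTTL)4 unit; bridging carboxylates not drawn) | CCOC(=O)/C=C/c1cc(OC)c(OCc2cc(OC)c(O[Si](C(C)C)(C(C)C)C(C)C)c(OC)c2)c(c1)C(=[Rh])C(=O)OCC | intermediate
11 | (2S,3R)-cis diester | COc1cc([C@H]2Oc3c(OC)cc(/C=C/C(=O)OCC)cc3[C@H]2C(=O)OCC)cc(OC)c1O[Si](C(C)C)(C(C)C)C(C)C | intermediate
12 | (2S,3S)-trans diester | COc1cc([C@H]2Oc3c(OC)cc(/C=C/C(=O)OCC)cc3[C@@H]2C(=O)OCC)cc(OC)c1O[Si](C(C)C)(C(C)C)C(C)C | intermediate
13 | (2S,3R)-trans diol | COc1cc([C@H]2Oc3c(OC)cc(/C=C/CO)cc3[C@@H]2CO)cc(OC)c1O[Si](C(C)C)(C(C)C)C(C)C | intermediate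
14 | 4-hydroxybenzoic acid | OC(=O)c1ccc(O)cc1 | starting material
15 | tert-butyldimethylsilyl 4-(tert-butyldimethylsilyloxy)benzoate | CC(C)(C)[Si](C)(C)OC(=O)c1ccc(O[Si](C)(C)C(C)(C)C)cc1 | intermediate
16 | 4-(tert-butyldimethylsilyloxy)benzoic acid | OC(=O)c1ccc(O[Si](C)(C)C(C)(C)C)cc1 | intermediate
17 | tris-silyl ether of the target | COc1cc([C@H]2Oc3c(OC)cc(/C=C/COC(=O)c4ccc(O[Si](C)(C)C(C)(C)C)cc4)cc3[C@@H]2COC(=O)c2ccc(O[Si](C)(C)C(C)(C)C)cc2)cc(OC)c1O[Si](C(C)C)(C(C)C)C(C)C | intermediate
18 | quiquesetinerviusin B | COc1cc([C@H]2Oc3c(OC)cc(/C=C/COC(=O)c4ccc(O)cc4)cc3[C@@H]2COC(=O)c2ccc(O)cc2)cc(OC)c1O | target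

**Step count and risks**

Total step count: 11. Longest linear sequence: 10 steps (1, 2, 3, 4, 5, 6, 7, 8, 10, 11, from syringaldehyde 1).

**Step 5.**
- What may go wrong: oxidative addition and palladation are slowed at an iodide flanked by the bulky benzyloxy group, so that metal-induced loss of nitrogen from 8 or 9 overtakes the coupling.
- Fallback (sets out from 7, comes back at 9): the two-carbon unit is brought in at the ester level and the diazo group is added afterwards. The Reformatsky reagent made from ethyl bromoacetate and zinc in THF is coupled with 7 in a Negishi-type alpha-arylation (Pd(dba)2, XPhos, THF, rt to 50 °C) to give the ethyl arylacetate F1. Regitz diazo transfer to its doubly activated CH2 group (4-acetamidobenzenesulfonyl azide, DBU, MeCN, 0 °C to rt) then gives 9.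

**Step 6.**
- What may go wrong: poor discrimination between the two enantiotopic benzylic hydrogens, because the di-ortho-substituted aryl ether is twisted out of the plane of ring A and the ester is ethyl rather than methyl.
- Fallback (sets out from 7, comes back at 13): stereocontrol is shared between a covalently bound lactamide auxiliary and a prolinate catalyst, a pairing that in this class of insertion closes the ring directly to the trans isomer.
  - Ethyl (S)-lactate heated with pyrrolidine gives (S)-2-hydroxy-1-(pyrrolidin-1-yl)propan-1-one F2.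
  - Bromoacetyl bromide and pyridine convert it into the lactamide bromoacetate F3.
  - N,N'-ditosylhydrazine with DBU turns this into the lactamide diazoacetate F4.
  - F4 replaces 8 in the coupling of step 5 and gives the auxiliary-bearing aryl diazoacetate F5.
  - The appropriate enantiomer of Rh2(DOSP)4 (dirhodium tetrakis[N-(4-dodecylbenzenesulfonyl)prolinate]) in CH2Cl2 at rt should close it to the (2S,3S)-trans lactamide ester F6.
  - DIBAL-H as in step 8 cleaves both ester groups and delivers 13, so step 7 is not needed on this path.

**Step 11.**
- What may go wrong: phenoxides set free by fluoride attack the ester carbonyls (acyl transfer, loss of the cinnamyl-type ester), or the unveiled ring C phenoxide opens the C2–O1 bond through a p-quinone methide and scrambles C2.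
- Fallback (sets out from 13, comes back at 18): the only silyl group is removed before any ester is present, and no phenol is protected afterwards. TBAF/AcOH in THF converts 13 into the free phenolic diol F7. A chemoselective Mitsunobu esterification with unprotected 14 (2.5 equiv, PPh3, DIAD, THF, 0 °C) then acylates both primary alcohols, because the carboxylic acid is by far the most acidic pronucleophile present. This gives 18 directly, and steps 9 and 10 drop out.

**Further compounds**
F1 | step 5 | ethyl (E)-3-[3-(2-ethoxy-2-oxoethyl)-5-methoxy-4-{[3,5-dimethoxy-4-(triisopropylsilyloxy)benzyl]oxy}phenyl]acrylate | CCOC(=O)/C=C/c1cc(OC)c(OCc2cc(OC)c(O[Si](C(C)C)(C(C)C)C(C)C)c(OC)c2)c(c1)CC(=O)OCC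
F2 | step 6 | (S)-2-hydroxy-1-(pyrrolidin-1-yl)propan-1-one | C[C@H](O)C(=O)N1CCCC1
F3 | step 6 | (S)-1-oxo-1-(pyrrolidin-1-yl)propan-2-yl bromoacetate | C[C@H](OC(=O)CBr)C(=O)N1CCCC1
F4 | step 6 | (S)-1-oxo-1-(pyrrolidin-1-yl)propan-2-yl diazoacetate | C[C@H](OC(=O)C=[N+]=[N-])C(=O)N1CCCC1
F5 | step 6 | analogue of 9 with the (S)-lactamide ester on the diazo carbon | CCOC(=O)/C=C/c1cc(OC)c(OCc2cc(OC)c(O[Si](C(C)C)(C(C)C)C(C)C)c(OC)c2)c(c1)C(=[N+]=[N-])C(=O)O[C@@H](C)C(=O)N1CCCC1
F6 | step 6 | (2S,3S)-trans analogue of 12 with the (S)-lactamide ester at C3 | COc1cc([C@H]2Oc3c(OC)cc(/C=C/C(=O)OCC)cc3[C@@H]2C(=O)O[C@@H](C)C(=O)N2CCCC2)cc(OC)c1O[Si](C(C)C)(C(C)C)C(C)C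
F7 | step 11 | 4-{(2S,3R)-3-(hydroxymethyl)-5-[(E)-3-hydroxyprop-1-enyl]-7-methoxy-2,3-dihydrobenzofuran-2-yl}-2,6-dimethoxyphenol | COc1cc([C@H]2Oc3c(OC)cc(/C=C/CO)cc3[C@@H]2CO)cc(OC)c1O
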